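**Plan**

- Retrosynthesis: (1) unmask the aldehyde, ketone and acid; (2) cut, in one event, the ring O–C2 bond of the 5,5-dimethylfuran-2(5H)-ylidene ring and the bond from the exocyclic alkene carbon to its formyl carbon, which leads back to an open-chain (Z)-enynol; (3) cut the C2–C3 bond between the two stereocentres by a [3,3] shift of an allylic ester; (4) cut that ester into a C9 acid and a C12 carbinol.
- Forward: acid 4 (Grignard reagent + diketene) and carbinol 13 (aldehyde, bromo-olefination, alkynylation, cis-hydrogenation) are esterified; Ireland–Claisen rearrangement and HBr elimination give the complete C20 chain as a (Z)-enynol; the only ring is closed in step 11 and the masks are then removed.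
- Stereochemistry: one carbinol centre (C5 of 12) is set by catalytic asymmetric alkynylation; the chair Ireland–Claisen transition state carries it to the vicinal C2/C3 pair (2R,3S); the E geometry of the tetrasubstituted exocyclic alkene comes from anti addition across the alkyne.
- Enabling feature: in the ring O1–C2(=C)–C3H=C4H–C5Me2 the ether oxygen sits on a tertiary carbon joined through a cis CH=CH to C2, and across the exocyclic C2=C bond it is trans to the formyl carbon. This is the pattern left by a 5-exo-dig anti addition of that oxygen and a one-carbon electrophile to an alkyne.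

Key step: step 11

Assumption: the (S,S)-ProPhenol ligand is taken to give the 5S alcohol 12; the sense of induction is to be confirmed, and the (R,R)-ligand is used if it is opposite.

**Step 1**
Reactants: 1 2-(3-chloropropyl)-2-methyl-1,3-dioxolane; 2 diketene (4-methylideneoxetan-2-one)
Product: 4 3-methylidene-6-(2-methyl-1,3-dioxolan-2-yl)hexanoic acid, via Grignard reagent 3 (not isolated)
Conditions: Mg, THF, 50 °C; then 2, NiCl2 (5 mol %), THF, −20 → 0 °C; cold aq. citric acid to pH 4
Reagents that add atoms: none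
Why: Nickel-catalysed Kumada-type cross-coupling of the alkyl Grignard reagent at the vinylic C–O bond of diketene should open the β-lactone to the 3-methylidene alkanoic acid.

**Step 2**
Reactants: 5 3,3-diethoxypropan-1-ol
Product: 6 3,3-diethoxypropanal
Conditions: TEMPO (10 mol %), PhI(OAc)2 (1.1 equiv), CH2Cl2, rt; used crude
Reagents that add atoms: none
Why: Oxoammonium (TEMPO) oxidation of a primary alcohol should stop at the aldehyde under nearly neutral conditions that leave the acetal intact.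

**Step 3**
Reactants: 6 3,3-diethoxypropanal; 7 N-methoxy-N-methyl-2-(triphenyl-λ5-phosphanylidene)acetamide
Product: 9 (2Z)-2-bromo-5,5-diethoxy-N-methoxy-N-methylpent-2-enamide, via bromo ylide 8 (not isolated)
Conditions: 7, NBS (1.05 equiv), CH2Cl2, −20 °C; then 6, rt → 40 °C
Reagents that add atoms: N-bromosuccinimide O=C1CCC(=O)N1Br
Why: Bromination of the stabilized ylide and deprotonation by succinimide anion give the α-bromo ylide, whose Wittig olefination should place bromine cis to the alkyl chain (Z), as is usual for α-halo stabilized ylides.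

**Step 4**
Reactants: 9 (2Z)-2-bromo-5,5-diethoxy-N-methoxy-N-methylpent-2-enamide
Product: 10 (2Z)-2-bromo-5,5-diethoxypent-2-enal
Conditions: DIBAL-H (1.3 equiv), THF, −78 °C; aq. Rochelle salt
Reagents that add atoms: none
Why: Hydride reduction of an N-methoxy-N-methyl amide should stop at the aldehyde because the chelated tetrahedral intermediate survives until work-up.

**Step 5**
Reactants: 10 (2Z)-2-bromo-5,5-diethoxypent-2-enal; 11 trimethyl[(2-methylbut-3-yn-2-yl)oxy]silane
Product: 12 (3Z,5S)-4-bromo-1,1-diethoxy-8-methyl-8-[(trimethylsilyl)oxy]non-3-en-6-yn-5-ol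
Conditions: 11 (3 equiv), Me2Zn (3 equiv), (S,S)-ProPhenol (20 mol %), Ph3P=O (40 mol %), toluene, 4 °C; aq. NH4Cl
Reagents that add atoms: none
Why: Catalytic enantioselective zinc alkynylide addition to an enal, in which the dinuclear zinc–ProPhenol catalyst should deliver the alkynyl group to one aldehyde face and so set C5 (S), the only stereocentre introduced by reagent control.

**Step 6**
Reactants: 12 (3Z,5S)-4-bromo-1,1-diethoxy-8-methyl-8-[(trimethylsilyl)oxy]non-3-en-6-yn-5-ol
Product: 13 (3Z,5S,6Z)-4-bromo-1,1-diethoxy-8-methyl-8-[(trimethylsilyl)oxy]nona-3,6-dien-5-ol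
Conditions: H2 (1 atm), Lindlar catalyst, quinoline, EtOAc, rt
Reagents that add atoms: none
Why: Lindlar semi-hydrogenation should add hydrogen syn to the isolated alkyne to give the cis alkene, with the trisubstituted bromoalkene left untouched on the poisoned catalyst.

**Step 7**
Reactants: 13 (3Z,5S,6Z)-4-bromo-1,1-diethoxy-8-methyl-8-[(trimethylsilyl)oxy]nona-3,6-dien-5-ol; 4 3-methylidene-6-(2-methyl-1,3-dioxolan-2-yl)hexanoic acid
Product: 14 (3Z,5S,6Z)-4-bromo-1,1-diethoxy-8-methyl-8-[(trimethylsilyl)oxy]nona-3,6-dien-5-yl 3-methylidene-6-(2-methyl-1,3-dioxolan-2-yl)hexanoate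
Conditions: DCC (1.2 equiv), DMAP (5 mol %), CH2Cl2, −10 → 0 °C
Reagents that add atoms: none
Why: Steglich esterification of the only free (secondary) hydroxyl, run cold with little DMAP so that the β,γ-unsaturated acyl group should not move into conjugation; the carbinol centre is not touched.

**Step 8**
Reactants: 14 (3Z,5S,6Z)-4-bromo-1,1-diethoxy-8-methyl-8-[(trimethylsilyl)oxy]nona-3,6-dien-5-yl 3-methylidene-6-(2-methyl-1,3-dioxolan-2-yl)hexanoate
Product: 17 (2R,3S,4Z,6Z)-4-bromo-3-(2,2-diethoxyethyl)-8-methyl-2-[5-(2-methyl-1,3-dioxolan-2-yl)pent-1-en-2-yl]-8-[(trimethylsilyl)oxy]nona-4,6-dienoic acid, via silyl ketene acetal 15 (not isolated), via trimethylsilyl ester 16 (not isolated)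
Conditions: LDA (1.2 equiv), TMSCl (1.5 equiv), THF–DMPU (4:1), −78 °C; then rt → 40 °C; aq. citric acid
Reagents that add atoms: none
Why: Ireland–Claisen rearrangement, in which the Z(O) ketene acetal 15 (alkenyl group cis to OSiMe3, favoured in THF–DMPU) should react through a chair transition state with the diethoxyethyl group of the (Z)-bromoalkene and the cis-alkenyl group on the (S)-carbinol carbon both equatorial, so that the carbinol configuration is relayed suprafacially to C3 (S) and C2 (R, syn), the new bromoalkene has H anti to Br, and the hindered cis-alkene arm stays out of the [3,3] shift.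

**Step 9**
Reactants: 17 (2R,3S,4Z,6Z)-4-bromo-3-(2,2-diethoxyethyl)-8-methyl-2-[5-(2-methyl-1,3-dioxolan-2-yl)pent-1-en-2-yl]-8-[(trimethylsilyl)oxy]nona-4,6-dienoic acid
Product: 18 (2R,3S,6Z)-3-(2,2-diethoxyethyl)-8-hydroxy-8-methyl-2-[5-(2-methyl-1,3-dioxolan-2-yl)pent-1-en-2-yl]non-6-en-4-ynoic acid
Conditions: TBAF·3H2O (5 equiv), DMF, 60 °C; aq. NH4Cl
Reagents that add atoms: none
Why: Fluoride-mediated anti E2 dehydrobromination (vinylic H trans to Br) should give the conjugated (Z)-enyne while the same reagent removes the tertiary silyl ether, and the carboxylate formed first shields the C2–H from epimerization.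

**Step 10**
Reactants: 18 (2R,3S,6Z)-3-(2,2-diethoxyethyl)-8-hydroxy-8-methyl-2-[5-(2-methyl-1,3-dioxolan-2-yl)pent-1-en-2-yl]non-6-en-4-ynoic acid
Product: 19 2-(trimethylsilyl)ethyl (2R,3S,6Z)-3-(2,2-diethoxyethyl)-8-hydroxy-8-methyl-2-[5-(2-methyl-1,3-dioxolan-2-yl)pent-1-en-2-yl]non-6-en-4-ynoate
Conditions: 2-(trimethylsilyl)ethanol (1.5 equiv), PPh3, DIAD, THF, 0 °C → rt
Reagents that add atoms: 2-(trimethylsilyl)ethanol C[Si](C)(C)CCO
Why: Mitsunobu esterification activates the primary alcohol and not the acid, so the epimerizable C2 centre should be safe and the tertiary alcohol does not react; the ester is needed to keep the carboxyl group from adding to the alkyne in step 11.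

**Step 11**
Reactants: 19 2-(trimethylsilyl)ethyl (2R,3S,6Z)-3-(2,2-diethoxyethyl)-8-hydroxy-8-methyl-2-[5-(2-methyl-1,3-dioxolan-2-yl)pent-1-en-2-yl]non-6-en-4-ynoate
Product: 22 2-(trimethylsilyl)ethyl (2R,3S,4E)-3-(2,2-diethoxyethyl)-4-(5,5-dimethylfuran-2(5H)-ylidene)-2-[5-(2-methyl-1,3-dioxolan-2-yl)pent-1-en-2-yl]-5-oxopentanoate, via mixed orthoformate 20 (not isolated), via diethyl acetal 21 (not isolated)
Conditions: (i) HC(OEt)3 (10 equiv), PPTS (5 mol %), 4 Å MS, CH2Cl2, rt, concentrate; (ii) PtCl2 (5 mol %), 1,5-cyclooctadiene (20 mol %), toluene, 40 °C; (iii) wet SiO2, cat. oxalic acid (pH about 4), CH2Cl2, 0 °C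
Reagents that add atoms: triethyl orthoformate CCOC(OCC)OCC; water O
Why: Proposed new method: the tertiary alcohol is first tethered to the future formyl carbon as the mixed orthoformate 20; Pt(II) activation of the alkyne then triggers anti attack of that oxygen at the proximal alkyne carbon, the oxonium ion expels the stabilized diethoxycarbenium ion, and this recombines at the platinum-bearing carbon with retention (a 1,3 O-to-C shift). The closest known reaction types are the Pt(II)/Au(I)-catalysed carboalkoxylation of alkynes, in which acetal, allyl or benzyl groups migrate from oxygen to the vinyl-metal carbon, and the π-acid cycloisomerization of (Z)-2-en-4-yn-1-ols to 5-ylidene-2,5-dihydrofurans. The dihydrofuran ring closes in the 5-exo-dig mode, favoured over 6-endo by the cis alkene and the gem-dimethyl group, which hold the oxygen over the proximal alkyne carbon. No stereocentre is formed; the E geometry of the tetrasubstituted exocyclic alkene follows from anti oxyplatination and retentive C–C bond formation, and the same isomer should be the thermodynamic one of the push–pull enal after the buffered hydrolysis of the very labile vinylogous acetal 21. If protodemetalation intervenes, the exocyclic enol ether formed is captured at the same carbon by the diethoxycarbenium ion, so both paths converge on 21. The step needs oxygen attack to outrun 1,5-enyne cycloisomerization with the 1,1-disubstituted alkene and lactonization, which the pre-organized tethered oxygen and the ester on the carboxyl group should secure.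

**Step 12**
Reactants: 22 2-(trimethylsilyl)ethyl (2R,3S,4E)-3-(2,2-diethoxyethyl)-4-(5,5-dimethylfuran-2(5H)-ylidene)-2-[5-(2-methyl-1,3-dioxolan-2-yl)pent-1-en-2-yl]-5-oxopentanoate
Product: 23 (2R,3S,4E)-3-(2,2-diethoxyethyl)-4-(5,5-dimethylfuran-2(5H)-ylidene)-2-[5-(2-methyl-1,3-dioxolan-2-yl)pent-1-en-2-yl]-5-oxopentanoic acid
Conditions: TBAF (1 M in THF, 2.5 equiv), THF, 0 °C → rt; aq. NH4Cl
Reagents that add atoms: none
Why: Fluoride-induced β-elimination of the 2-(trimethylsilyl)ethyl ester should release the carboxylate without acid or hydroxide, and the non-enolizable push–pull enal and the acetals tolerate it.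

**Step 13**
Reactants: 23 (2R,3S,4E)-3-(2,2-diethoxyethyl)-4-(5,5-dimethylfuran-2(5H)-ylidene)-2-[5-(2-methyl-1,3-dioxolan-2-yl)pent-1-en-2-yl]-5-oxopentanoic acid
Product: 24 (2R,3S,4E)-4-(5,5-dimethylfuran-2(5H)-ylidene)-5-oxo-2-(6-oxohept-1-en-2-yl)-3-(2-oxoethyl)pentanoic acid (CNP0150297.1)
Conditions: AcOH–THF–H2O (3:1:1), 40 °C
Reagents that add atoms: water O
Why: Mild acid-catalysed hydrolysis should unmask the aldehyde and the methyl ketone together, while any hydration of the vinylogous formate ring is reversible and re-closes to the conjugated ring with the thermodynamic E geometry.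

**Compound list**

1 | 2-(3-chloropropyl)-2-methyl-1,3-dioxolane | ClCCCC1(C)OCCO1 | starting material
2 | diketene (4-methylideneoxetan-2-one) | C=C1CC(=O)O1 | starting material
3 | [3-(2-methyl-1,3-dioxolan-2-yl)propyl]magnesium chloride | Cl[Mg]CCCC1(C)OCCO1 | intermediate
4 | 3-methylidene-6-(2-methyl-1,3-dioxolan-2-yl)hexanoic acid | C=C(CCCC1(C)OCCO1)CC(=O)O | intermediate
5 | 3,3-diethoxypropan-1-ol | CCOC(CCO)OCC | starting material
6 | 3,3-diethoxypropanal | CCOC(CC=O)OCC | intermediate
7 | N-methoxy-N-methyl-2-(triphenyl-λ5-phosphanylidene)acetamide | CON(C)C(=O)C=P(c1ccccc1)(c1ccccc1)c1ccccc1 | starting material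
8 | 2-bromo-N-methoxy-N-methyl-2-(triphenyl-λ5-phosphanylidene)acetamide | CON(C)C(=O)C(Br)=P(c1ccccc1)(c1ccccc1)c1ccccc1 | intermediate
9 | (2Z)-2-bromo-5,5-diethoxy-N-methoxy-N-methylpent-2-enamide | CCOC(OCC)C/C=C(\Br)C(=O)N(C)OC | intermediate
10 | (2Z)-2-bromo-5,5-diethoxypent-2-enal | CCOC(OCC)C/C=C(\Br)C=O | intermediate
11 | trimethyl[(2-methylbut-3-yn-2-yl)oxy]silane | C#CC(C)(C)O[Si](C)(C)C | starting material
12 | (3Z,5S)-4-bromo-1,1-diethoxy-8-methyl-8-[(trimethylsilyl)oxy]non-3-en-6-yn-5-ol | CCOC(OCC)C/C=C(\Br)[C@@H](O)C#CC(C)(C)O[Si](C)(C)C | intermediate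
13 | (3Z,5S,6Z)-4-bromo-1,1-diethoxy-8-methyl-8-[(trimethylsilyl)oxy]nona-3,6-dien-5-ol | CCOC(OCC)C/C=C(\Br)[C@@H](O)/C=C\C(C)(C)O[Si](C)(C)C | intermediate
14 | (3Z,5S,6Z)-4-bromo-1,1-diethoxy-8-methyl-8-[(trimethylsilyl)oxy]nona-3,6-dien-5-yl 3-methylidene-6-(2-methyl-1,3-dioxolan-2-yl)hexanoate | CCOC(OCC)C/C=C(\Br)[C@@H](OC(=O)CC(=C)CCCC1(C)OCCO1)/C=C\C(C)(C)O[Si](C)(C)C | intermediate
15 | (Z)-O-trimethylsilyl ketene acetal of ester 14 (alkenyl group cis to OSiMe3) | CCOC(OCC)C/C=C(\Br)[C@@H](O/C(O[Si](C)(C)C)=C/C(=C)CCCC1(C)OCCO1)/C=C\C(C)(C)O[Si](C)(C)C | intermediate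
16 | trimethylsilyl ester of acid 17 | C=C(CCCC1(C)OCCO1)[C@H](C(=O)O[Si](C)(C)C)[C@H](CC(OCC)OCC)/C(Br)=C/C=C\C(C)(C)O[Si](C)(C)C | intermediate
17 | (2R,3S,4Z,6Z)-4-bromo-3-(2,2-diethoxyethyl)-8-methyl-2-[5-(2-methyl-1,3-dioxolan-2-yl)pent-1-en-2-yl]-8-[(trimethylsilyl)oxy]nona-4,6-dienoic acid | C=C(CCCC1(C)OCCO1)[C@H](C(=O)O)[C@H](CC(OCC)OCC)/C(Br)=C/C=C\C(C)(C)O[Si](C)(C)C | intermediate
18 | (2R,3S,6Z)-3-(2,2-diethoxyethyl)-8-hydroxy-8-methyl-2-[5-(2-methyl-1,3-dioxolan-2-yl)pent-1-en-2-yl]non-6-en-4-ynoic acid | C=C(CCCC1(C)OCCO1)[C@H](C(=O)O)[C@H](CC(OCC)OCC)C#C/C=C\C(C)(C)O | intermediate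
19 | 2-(trimethylsilyl)ethyl (2R,3S,6Z)-3-(2,2-diethoxyethyl)-8-hydroxy-8-methyl-2-[5-(2-methyl-1,3-dioxolan-2-yl)pent-1-en-2-yl]non-6-en-4-ynoate | C=C(CCCC1(C)OCCO1)[C@H](C(=O)OCC[Si](C)(C)C)[C@H](CC(OCC)OCC)C#C/C=C\C(C)(C)O | intermediate
20 | 2-(trimethylsilyl)ethyl (2R,3S,6Z)-8-(diethoxymethoxy)-3-(2,2-diethoxyethyl)-8-methyl-2-[5-(2-methyl-1,3-dioxolan-2-yl)pent-1-en-2-yl]non-6-en-4-ynoate | C=C(CCCC1(C)OCCO1)[C@H](C(=O)OCC[Si](C)(C)C)[C@H](CC(OCC)OCC)C#C/C=C\C(C)(C)OC(OCC)OCC | intermediate
21 | 2-(trimethylsilyl)ethyl (2R,3S,4E)-5,5-diethoxy-3-(2,2-diethoxyethyl)-4-(5,5-dimethylfuran-2(5H)-ylidene)-2-[5-(2-methyl-1,3-dioxolan-2-yl)pent-1-en-2-yl]pentanoate | C=C(CCCC1(C)OCCO1)[C@H](C(=O)OCC[Si](C)(C)C)[C@H](CC(OCC)OCC)/C(C(OCC)OCC)=C1/C=CC(C)(C)O1 | intermediate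
22 | 2-(trimethylsilyl)ethyl (2R,3S,4E)-3-(2,2-diethoxyethyl)-4-(5,5-dimethylfuran-2(5H)-ylidene)-2-[5-(2-methyl-1,3-dioxolan-2-yl)pent-1-en-2-yl]-5-oxopentanoate | C=C(CCCC1(C)OCCO1)[C@H](C(=O)OCC[Si](C)(C)C)[C@H](CC(OCC)OCC)/C(C=O)=C1/C=CC(C)(C)O1 | intermediate
23 | (2R,3S,4E)-3-(2,2-diethoxyethyl)-4-(5,5-dimethylfuran-2(5H)-ylidene)-2-[5-(2-methyl-1,3-dioxolan-2-yl)pent-1-en-2-yl]-5-oxopentanoic acid | C=C(CCCC1(C)OCCO1)[C@H](C(=O)O)[C@H](CC(OCC)OCC)/C(C=O)=C1/C=CC(C)(C)O1 | intermediate
24 | (2R,3S,4E)-4-(5,5-dimethylfuran-2(5H)-ylidene)-5-oxo-2-(6-oxohept-1-en-2-yl)-3-(2-oxoethyl)pentanoic acid | C=C(CCCC(C)=O)[C@H](C(=O)O)[C@H](CC=O)/C(C=O)=C1/C=CC(C)(C)O1 | target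

**Step count and risks**

Total steps: 13. Longest linear sequence: 12 steps (steps 2–13, from 5 to 24); step 1 is a one-step branch that joins at step 7.

Steps most likely to fail:

1. Step 11 (proposed new method). The diethoxymethyl group may leave oxygen before the alkyne is attacked, the vinyl-platinum species may be protonated without carbon transfer, or the π-acid may be diverted into cycloisomerization of the 1,5-enyne, so that ring closure and C-formylation do not occur together. The fallback uses known chemistry and sets out from 19. Cationic gold(I) cycloisomerization of the free (Z)-enynol [(Ph3P)AuCl/AgOTf, CH2Cl2, rt] should give the exocyclic dienol ether 2-(trimethylsilyl)ethyl (2R,3R,4Z)-3-(2,2-diethoxyethyl)-4-(5,5-dimethylfuran-2(5H)-ylidene)-2-[5-(2-methyl-1,3-dioxolan-2-yl)pent-1-en-2-yl]butanoate F1. Vilsmeier–Haack formylation (POCl3, DMF, 0 °C; aq. NaOAc) at the exocyclic enol-ether carbon then gives the enal, and the route is rejoined at 22.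

2. Step 8. Mixed enolate geometry may erode the syn selectivity, and the doubly allylic ester may ionize or undergo a competing [3,3] shift through its second allylic arm. The fallback sets out from 12, before the semi-hydrogenation, so that only one allylic arm is present. Steglich esterification of 12 with 4 gives (3Z,5S)-4-bromo-1,1-diethoxy-8-methyl-8-[(trimethylsilyl)oxy]non-3-en-6-yn-5-yl 3-methylidene-6-(2-methyl-1,3-dioxolan-2-yl)hexanoate F2. Ireland–Claisen rearrangement of this propargylic–allylic ester should give (2R,3S,4Z)-4-bromo-3-(2,2-diethoxyethyl)-8-methyl-2-[5-(2-methyl-1,3-dioxolan-2-yl)pent-1-en-2-yl]-8-[(trimethylsilyl)oxy]non-4-en-6-ynoic acid F3. Lindlar semi-hydrogenation of the alkyne then rejoins the route at 17.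

3. Step 5. Facial selectivity in the zinc alkynylide addition to the α-bromo enal may be poor, or methyl transfer may compete. The fallback sets out from 9. Addition of the lithium acetylide of 11 (n-BuLi, THF, −78 °C) to the N-methoxy-N-methyl amide gives the ynone (3Z)-4-bromo-1,1-diethoxy-8-methyl-8-[(trimethylsilyl)oxy]non-3-en-6-yn-5-one F4. Ru–TsDPEN-catalysed asymmetric transfer hydrogenation of this alkynyl ketone (i-PrOH) then sets the carbinol centre, and the route is rejoined at 12.

**Further compounds**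

F1 | step 11 | 2-(trimethylsilyl)ethyl (2R,3R,4Z)-3-(2,2-diethoxyethyl)-4-(5,5-dimethylfuran-2(5H)-ylidene)-2-[5-(2-methyl-1,3-dioxolan-2-yl)pent-1-en-2-yl]butanoate | C=C(CCCC1(C)OCCO1)[C@H](C(=O)OCC[Si](C)(C)C)[C@H](CC(OCC)OCC)/C=C1/C=CC(C)(C)O1
F2 | step 8 | (3Z,5S)-4-bromo-1,1-diethoxy-8-methyl-8-[(trimethylsilyl)oxy]non-3-en-6-yn-5-yl 3-methylidene-6-(2-methyl-1,3-dioxolan-2-yl)hexanoate | CCOC(OCC)C/C=C(\Br)[C@@H](OC(=O)CC(=C)CCCC1(C)OCCO1)C#CC(C)(C)O[Si](C)(C)C
F3 | step 8 | (2R,3S,4Z)-4-bromo-3-(2,2-diethoxyethyl)-8-methyl-2-[5-(2-methyl-1,3-dioxolan-2-yl)pent-1-en-2-yl]-8-[(trimethylsilyl)oxy]non-4-en-6-ynoic acid | C=C(CCCC1(C)OCCO1)[C@H](C(=O)O)[C@H](CC(OCC)OCC)/C(Br)=C/C#CC(C)(C)O[Si](C)(C)C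
F4 | step 5 | (3Z)-4-bromo-1,1-diethoxy-8-methyl-8-[(trimethylsilyl)oxy]non-3-en-6-yn-5-one | CCOC(OCC)C/C=C(\Br)C(=O)C#CC(C)(C)O[Si](C)(C)C
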